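**Retrosynthetic overview**

1. Local atom labels: C1 = CH–OAc, C2/C3 = epoxide carbons (C3 carries Me), C4, C5 = CH2, C6 = ring-fusion CH, C7 = side-chain carbon, C8, C9 = CH2, C10 = quaternary C–Me, C11–C15 = side chain; β = face of the C10 methyl. The dienol side chain comes last, by nickel-catalysed reductive C7–C11 coupling of core bromide 15 with bromodienol 21; acetate, α-epoxide and trans ring fusion are installed on dienone-ol 10 by hydroxyl-directed epoxidation and hydrogenation.
2. The seven-membered ring is closed through the C1–C10 bond by a strain-releasing Cope rearrangement of cis-divinylcyclopropane 8; the temporary cyclopropane C3–C4–C5 is cleaved in the same step, and the resulting allylboronate is oxidised to the C1 alcohol.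
3. Enabling feature: in the seven-membered ring, C2=C3 (the later epoxide) and the ring-fusion carbon C6 flank the C4 methylene in a 1,4-relationship, and the C1(O)–C10(quaternary) bond lies opposite C4. This is the imprint of a cis-divinylcyclopropane, with the cyclopentane (C6=C10) acting as one vinyl group and the C7 ketone conjugating the new C5=C6 alkene.
4. Cyclopropane 6 comes from (Z)-allylic alcohol 5 by Charette cyclopropanation (source of absolute configuration); 5 comes from Stille union of stannane 3 (from propargyl alcohol) with bromoenone 4.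
5. Ring order: cyclopentane (bought in 4) → temporary cyclopropane (step 3) → cycloheptane (step 6, last carbocycle) → oxirane on the finished skeleton (step 7).

Key step: step 6

Remark: compounds 1, 4 and 16, Cl2CHB(pin) and the acetonyl ylide are taken as commercial. The C7 configuration of 14 and 15 is not carried into the product, because step 17 passes through a C7 radical.

**Route**

Step 1
Reactants: 1 prop-2-yn-1-ol
Product: 3 (Z)-2-methyl-3-(tributylstannyl)prop-2-en-1-ol, via alkenylmagnesium chelate 2 (not isolated)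
Conditions: MeMgBr (3 equiv), CuI (10 mol%), Et2O, −10 °C to rt; then Bu3SnCl, THF, 0 °C to rt; aq. NH4Cl
Reagents that add atoms: methylmagnesium bromide, C[Mg]Br; tributyltin chloride, CCCC[Sn](Cl)(CCCC)CCCC
Why: Copper-catalysed anti-carbomagnesiation of the propargylic alkoxide places methyl on C2 and magnesium on C3 cis to the CH2O group through a five-membered chelate, and stannylation with retention fixes the Z geometry.

Step 2
Reactants: 3 (Z)-2-methyl-3-(tributylstannyl)prop-2-en-1-ol; 4 2-bromo-3-methylcyclopent-2-en-1-one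
Product: 5 2-[(1Z)-3-hydroxy-2-methylprop-1-en-1-yl]-3-methylcyclopent-2-en-1-one
Conditions: Pd(PPh3)4 (5 mol%), CuI (10 mol%), CsF (2 equiv), DMF, 45 °C
Reagents that add atoms: none
Why: Stille coupling of an alkenylstannane with an α-bromoenone should proceed with retention of the Z geometry, with fluoride and CuI accelerating transmetallation at the hindered α-carbon.

Step 3
Reactants: 5 2-[(1Z)-3-hydroxy-2-methylprop-1-en-1-yl]-3-methylcyclopent-2-en-1-one
Product: 6 2-[(1R,2S)-2-(hydroxymethyl)-2-methylcyclopropyl]-3-methylcyclopent-2-en-1-one (CH2OH and cyclopentenone cis)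
Conditions: Zn(CH2I)2·DME (from Et2Zn, CH2I2, DME; 2.2 equiv), (4R,5R)-2-butyl-N,N,N′,N′-tetramethyl-1,3,2-dioxaborolane-4,5-dicarboxamide (1.2 equiv), CH2Cl2, −10 °C to rt
Reagents that add atoms: diiodomethane, ICI
Why: Charette asymmetric Simmons–Smith cyclopropanation delivers CH2 syn to the allylic alkene only, so the Z geometry becomes the cis ring relationship, and the (4R,5R) ligand (the enantiomer that converts (E)-cinnamyl alcohol into the (1S,2S)-cyclopropylmethanol) should select the face leading to (1R,2S), while the electron-poor tetrasubstituted enone alkene stays untouched.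

Step 4
Reactants: 6 2-[(1R,2S)-2-(hydroxymethyl)-2-methylcyclopropyl]-3-methylcyclopent-2-en-1-one
Product: 7 (1S,2R)-1-methyl-2-(2-methyl-5-oxocyclopent-1-en-1-yl)cyclopropane-1-carbaldehyde
Conditions: Dess–Martin periodinane, NaHCO3, CH2Cl2, 0 °C; used at once
Reagents that add atoms: none
Why: Dess–Martin oxidation of a primary alcohol under buffered conditions cannot epimerise the product because the aldehyde α-carbon is quaternary.

Step 5
Reactants: 7 (1S,2R)-1-methyl-2-(2-methyl-5-oxocyclopent-1-en-1-yl)cyclopropane-1-carbaldehyde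
Product: 8 3-methyl-2-[(1R,2R)-2-methyl-2-[(E)-2-(4,4,5,5-tetramethyl-1,3,2-dioxaborolan-2-yl)ethenyl]cyclopropyl]cyclopent-2-en-1-one (alkenyl and cyclopentenone cis)
Conditions: Cl2CHB(pin) (2 equiv), CrCl2 (8 equiv), LiI (4 equiv), THF, 20 °C
Reagents that add atoms: 2-(dichloromethyl)-4,4,5,5-tetramethyl-1,3,2-dioxaborolane, CC1(C)OB(OC1(C)C)C(Cl)Cl
Why: Takai–Utimoto boryl-olefination adds the geminal dichromium reagent to the aldehyde only (the ketone is inert) and should give the (E)-alkenylboronate at a temperature below the onset of rearrangement of the hindered divinylcyclopropane.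

Step 6
Reactants: 8 3-methyl-2-[(1R,2R)-2-methyl-2-[(E)-2-(4,4,5,5-tetramethyl-1,3,2-dioxaborolan-2-yl)ethenyl]cyclopropyl]cyclopent-2-en-1-one
Product: 10 4-hydroxy-3a,6-dimethyl-3,3a,4,7-tetrahydroazulen-1(2H)-one (local labels: 1α-OH, 10β-Me, C2=C3, C5=C6, C7 ketone), via cyclic allylboronate 9 (not isolated)
Conditions: PhMe (degassed), 100 °C; then NaBO3·4H2O, THF/pH 7 buffer, 0 °C to rt
Reagents that add atoms: sodium perborate tetrahydrate (oxygen of the hydroxyl group), [Na+].[O-]OB=O
Why: Proposed new method: heating 8 should trigger the concerted [3,3]-sigmatropic (Cope) rearrangement of the cis-1,2-dialkenylcyclopropane through the endo,endo boat transition state, in which the strained C3–C5 bond breaks while C1 of the (E)-alkenylboronate bonds to C10, the β-carbon of the enone, to give cyclohepta-1,4-diene 9, whose allylic C–B bond is then oxidised with retention. The closest known reaction type is the cis-divinylcyclopropane–cycloheptadiene rearrangement, documented for cyclopentenyl- and oxygen-substituted divinylcyclopropanes including cases that create an angular methyl quaternary centre, together with [3,3] shifts that turn alkenylboronates into α-stereogenic allylboronates; a boryl group on the bonding terminus of a divinylcyclopropane is the undocumented element, and as boron is a spectator in a pericyclic step driven by about 25 kcal/mol of ring strain, no change of mechanism is expected. The seven-membered ring (C1, C2, C3, C4, C5, C6, C10) is closed by this strain-releasing ring expansion of the three-membered ring, the new C1–C10 σ-bond forming suprafacially on both alkenes, with the existing cyclopentene providing one of them. C10 is controlled by the cyclopropane stereocentres from step 3: both alkenyl groups must lie over the three-membered ring, so only one face of C6=C10 can reach C1, and the configuration of C3/C5 is relayed to the quaternary carbon (methyl β). C1 is controlled by the E geometry of the alkenylboronate: the E substituent (boron) points outward in the boat and ends up cis to C9 and trans to the C10 methyl, that is α, and the oxidation keeps this configuration. The step needs the boat pathway to outrun one-centre epimerisation of the cyclopropane and 1,3-boron migration in 9, which is secured by the cis geometry built stereospecifically from the Z-alkene, by having a single inward substituent (the C10 methyl; H at C1) so that about 100 °C should suffice, and by the pinacol ester, which is slow to undergo borotropic shift and would migrate suprafacially in any case.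

Step 7
Reactants: 10 4-hydroxy-3a,6-dimethyl-3,3a,4,7-tetrahydroazulen-1(2H)-one
Product: 11 2α,3α-epoxide of 10 (1α-OH, 2α,3α-epoxy, 10β-Me, C5=C6, C7 ketone)
Conditions: VO(acac)2 (5 mol%), t-BuOOH (1.5 equiv), CH2Cl2, 0 °C to rt
Reagents that add atoms: tert-butyl hydroperoxide, CC(C)(C)OO
Why: Vanadium-catalysed hydroxyl-directed epoxidation should deliver oxygen to the allylic C2=C3 alkene on the face of the C1 hydroxyl (α), as is usual for cyclohept-2-enols, and leave the electron-poor enone alkene alone.

Step 8
Reactants: 11 2α,3α-epoxy-1α-hydroxy dienone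
Product: 12 trans-fused epoxy hydroxy ketone (1α-OH, 2α,3α-epoxy, 6α-H, 10β-Me, C7 ketone)
Conditions: [Ir(cod)(PCy3)(py)]PF6 (5 mol%), H2 (1 atm), CH2Cl2, rt
Reagents that add atoms: none
Why: Hydroxyl-directed hydrogenation with the cationic iridium catalyst bound to the α-oriented homoallylic C1–OH should add H2 to the α face of C5=C6, anti to the C10 methyl, setting the trans ring fusion.

Step 9
Reactants: 12 trans-fused epoxy hydroxy ketone
Product: 13 1α-acetoxy-2α,3α-epoxy trans-fused C7 ketone
Conditions: Ac2O, pyridine, DMAP (cat.), CH2Cl2, 0 °C to rt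
Reagents that add atoms: acetic anhydride, CC(=O)OC(C)=O
Why: DMAP-catalysed acylation of the only hydroxyl group proceeds with retention at C1 under conditions too mild to epimerise C6.

Step 10
Reactants: 13 1α-acetoxy-2α,3α-epoxy trans-fused C7 ketone
Product: 14 7β-alcohol (1α-OAc, 2α,3α-epoxy, 6α-H, 7β-OH)
Conditions: NaBH4, MeOH/THF, −20 °C
Reagents that add atoms: none
Why: Borohydride reduction of the cyclopentanone from the less hindered α face should give mainly the 7β-alcohol, with acetate and epoxide inert at low temperature.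

Step 11
Reactants: 14 7β-alcohol
Product: 15 7α-bromide (1α-OAc, 2α,3α-epoxy, 6α-H, 7α-Br)
Conditions: CBr4, PPh3, 2,6-lutidine, CH2Cl2, 0 °C to rt
Reagents that add atoms: carbon tetrabromide, BrC(Br)(Br)Br
Why: Appel bromination converts the secondary alcohol into the bromide with inversion under neutral conditions that leave epoxide and acetate intact.

Step 12
Reactants: 16 ethyl but-2-ynoate
Product: 17 ethyl (2Z)-3-bromobut-2-enoate
Conditions: LiBr, AcOH, MeCN, reflux
Reagents that add atoms: lithium bromide, [Li+].[Br-]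
Why: Anti hydrobromination of the ynoate (bromide adds at the β-carbon, proton anti at the α-carbon) should give the Z isomer with bromine cis to the ester.

Step 13
Reactants: 17 ethyl (2Z)-3-bromobut-2-enoate
Product: 18 (2Z)-3-bromobut-2-en-1-ol
Conditions: i-Bu2AlH (2.2 equiv), CH2Cl2, −78 °C; Rochelle salt
Reagents that add atoms: none
Why: 1,2-Reduction of the enoate by the aluminium hydride leaves the alkenyl bromide and its geometry untouched.

Step 14
Reactants: 18 (2Z)-3-bromobut-2-en-1-ol
Product: 19 (2Z)-3-bromobut-2-enal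
Conditions: MnO2, CH2Cl2, rt; used at once
Reagents that add atoms: none
Why: MnO2 oxidises the allylic alcohol selectively and under neutral conditions that should not isomerise the Z alkene.

Step 15
Reactants: 19 (2Z)-3-bromobut-2-enal
Product: 20 (3E,5Z)-6-bromohepta-3,5-dien-2-one
Conditions: Ph3P=CHC(O)CH3, CH2Cl2, rt
Reagents that add atoms: 1-(triphenylphosphoranylidene)propan-2-one, CC(=O)C=P(c1ccccc1)(c1ccccc1)c1ccccc1
Why: Wittig olefination with a stabilised acyl ylide is E-selective for the new disubstituted alkene.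

Step 16
Reactants: 20 (3E,5Z)-6-bromohepta-3,5-dien-2-one
Product: 21 (3E,5Z)-6-bromo-2-methylhepta-3,5-dien-2-ol
Conditions: MeMgBr, CeCl3 (anhydrous), THF, −78 °C
Reagents that add atoms: methylmagnesium bromide, C[Mg]Br
Why: Cerium-mediated 1,2-addition of the methyl nucleophile to the dienone carbonyl suppresses conjugate addition and base-induced dehydrobromination.

Step 17
Reactants: 15 7α-bromide; 21 (3E,5Z)-6-bromo-2-methylhepta-3,5-dien-2-ol
Product: 22 target CNP0265175.1 (1α-OAc, 2α,3α-epoxy, 6α-H, 7α-[(2Z,4E)-6-hydroxy-6-methylhepta-2,4-dien-2-yl], 10β-Me)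
Conditions: NiBr2(dme) (10 mol%), 4,4′-di-tert-butyl-2,2′-bipyridine (12 mol%), Mn powder (3 equiv), NaI (0.5 equiv), DMA, rt
Reagents that add atoms: none
Why: Nickel-catalysed reductive cross-electrophile coupling of a secondary alkyl bromide with an alkenyl bromide should join the alkenylnickel species (oxidative addition with retention of the Z geometry) with the C7 radical on the α face, anti to the vicinal C5 substituent on C6 and to the β-methyl on C10, under neutral conditions that tolerate acetate, epoxide and the free tertiary alcohol.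

**Compound list**

1 | prop-2-yn-1-ol | C#CCO | starting material
2 | bromomagnesium (Z)-3-(bromomagnesio)-2-methylprop-2-en-1-olate (alkenylmagnesium chelate) | Br[Mg]/C=C(C)\CO[Mg]Br | intermediate
3 | (Z)-2-methyl-3-(tributylstannyl)prop-2-en-1-ol | CCCC[Sn](CCCC)(CCCC)/C=C(C)\CO | intermediate
4 | 2-bromo-3-methylcyclopent-2-en-1-one | CC1=C(Br)C(=O)CC1 | starting material
5 | 2-[(1Z)-3-hydroxy-2-methylprop-1-en-1-yl]-3-methylcyclopent-2-en-1-one | CC1=C(/C=C(C)\CO)C(=O)CC1 | intermediate
6 | 2-[(1R,2S)-2-(hydroxymethyl)-2-methylcyclopropyl]-3-methylcyclopent-2-en-1-one | OC[C@@]1(C)C[C@H]1C2=C(C)CCC2=O | intermediate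
7 | (1S,2R)-1-methyl-2-(2-methyl-5-oxocyclopent-1-en-1-yl)cyclopropane-1-carbaldehyde | O=C[C@@]1(C)C[C@H]1C2=C(C)CCC2=O | intermediate
8 | 3-methyl-2-[(1R,2R)-2-methyl-2-[(E)-2-(4,4,5,5-tetramethyl-1,3,2-dioxaborolan-2-yl)ethenyl]cyclopropyl]cyclopent-2-en-1-one | CC1(C)OB(OC1(C)C)/C=C/[C@@]2(C)C[C@H]2C3=C(C)CCC3=O | intermediate
9 | 3a,6-dimethyl-4-(4,4,5,5-tetramethyl-1,3,2-dioxaborolan-2-yl)-3,3a,4,7-tetrahydroazulen-1(2H)-one (1α-boryl, 10β-Me) | CC1(C)OB(OC1(C)C)[C@@H]2C=C(C)CC=C3C(=O)CC[C@]23C | intermediate
10 | 4-hydroxy-3a,6-dimethyl-3,3a,4,7-tetrahydroazulen-1(2H)-one (1α-OH, 10β-Me) | O[C@@H]1C=C(C)CC=C2C(=O)CC[C@]12C | intermediate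
11 | 2α,3α-epoxide of 10 (1α-OH, C5=C6, C7 ketone) | O[C@@H]1[C@@H]2O[C@]2(C)CC=C2C(=O)CC[C@]12C | intermediate
12 | trans-fused epoxy hydroxy ketone (1α-OH, 2α,3α-epoxy, 6α-H, 10β-Me, C7 ketone) | O[C@@H]1[C@@H]2O[C@]2(C)CC[C@H]2C(=O)CC[C@]12C | intermediate
13 | 1α-acetate of 12 | CC(=O)O[C@@H]1[C@@H]2O[C@]2(C)CC[C@H]2C(=O)CC[C@]12C | intermediate
14 | 7β-alcohol (1α-OAc, 2α,3α-epoxy, 6α-H) | CC(=O)O[C@@H]1[C@@H]2O[C@]2(C)CC[C@H]2[C@@H](O)CC[C@]12C | intermediate
15 | 7α-bromide (1α-OAc, 2α,3α-epoxy, 6α-H) | CC(=O)O[C@@H]1[C@@H]2O[C@]2(C)CC[C@H]2[C@H](Br)CC[C@]12C | intermediate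
16 | ethyl but-2-ynoate | CC#CC(=O)OCC | starting material
17 | ethyl (2Z)-3-bromobut-2-enoate | C/C(Br)=C/C(=O)OCC | intermediate
18 | (2Z)-3-bromobut-2-en-1-ol | C/C(Br)=C/CO | intermediate
19 | (2Z)-3-bromobut-2-enal | C/C(Br)=C/C=O | intermediate
20 | (3E,5Z)-6-bromohepta-3,5-dien-2-one | C/C(Br)=C/C=C/C(C)=O | intermediate
21 | (3E,5Z)-6-bromo-2-methylhepta-3,5-dien-2-ol | C/C(Br)=C/C=C/C(C)(C)O | intermediate
22 | CNP0265175.1 (1α-acetoxy-2α,3α-epoxy-7α-[(2Z,4E)-6-hydroxy-6-methylhepta-2,4-dien-2-yl] trans-hydroazulene) | CC(=O)O[C@@H]1[C@@H]2O[C@]2(C)CC[C@H]2[C@H](/C(C)=C\C=C\C(C)(C)O)CC[C@]12C | target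

**Totals and risks**

Total step count: 17 (main line steps 1–11 and 17; side-chain fragment steps 12–16). Longest linear sequence: 12 steps (1–11, then 17).

Three steps most likely to fail:

1. Step 6 (proposed new method). The inward C10 methyl may slow the rearrangement enough that stereomutation of the cyclopropane, boron migration or protodeboronation of the allylboronate compete, and the perborate work-up may attack the enone. Fallback with known chemistry, from 7 back to 10: aldehyde 7 is homologated by Wittig reaction with the ylide from [(4-methoxybenzyloxy)methyl]triphenylphosphonium chloride and NaN(SiMe3)2. The E isomer of the resulting enol ether, 2-[2-[(E)-2-(4-methoxybenzyloxy)ethenyl]-2-methylcyclopropyl]-3-methylcyclopent-2-en-1-one F1 (cis, configured as 8), is separated from the Z isomer and heated in toluene. Oxygen-substituted cis-divinylcyclopropanes are established Cope substrates, and the E-alkoxy group should end up α at C1 for the same reason as boron, giving the 1α-(4-methoxybenzyl) ether of 10 F2. DDQ in wet CH2Cl2 then cleaves the ether and returns 10.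

2. Step 17. The alkenylnickel intermediate may lose its Z geometry, radical capture at C7 may show poor facial selectivity, and the two hindered partners may prefer homocoupling or elimination. Fallback, from 12 to 22, builds the side chain stepwise with C7 set by thermodynamic control:
   - 12 is silylated (t-BuMe2SiOTf, 2,6-lutidine) to the silyl ether F3.
   - Reductive cyanation with TosMIC/KOt-Bu (van Leusen) gives the 7α-nitrile F4 after base equilibration to the trans arrangement.
   - i-Bu2AlH gives the 7α-aldehyde F5.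
   - Ohira–Bestmann homologation (K2CO3, MeOH) gives the terminal alkyne F6.
   - n-BuLi then ClCO2Me gives the ynoate F7.
   - Syn addition of Me2CuLi at −78 °C gives the (Z)-enoate F8, with C7 cis to the ester.
   - i-Bu2AlH gives the (Z)-allylic alcohol F9, and MnO2 the (Z)-enal F10.
   - Wittig reaction with Ph3P=CHC(O)CH3 gives the (Z,E)-dienone F11.
   - MeMgBr/CeCl3 gives the silylated tertiary alcohol F12.
   - Bu4NF gives the diol F13.
   - Ac2O/pyridine acetylates only the secondary C1 hydroxyl and gives 22.

3. Step 3. The cis-hydroxy enone may tie up its hydroxyl as a cyclic hemiketal, and the zinc carbenoid may react slowly or with low facial control at the hindered, cross-conjugated Z alkene. Fallback, from 1 and 4 back to 6, cyclopropanates before the cyclopentenone is attached: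
   - 1 is carbomagnesiated as in step 1 but quenched with iodine to give (Z)-3-iodo-2-methylprop-2-en-1-ol F14.
   - Charette cyclopropanation with the same ligand gives the cis-iodocyclopropylmethanol F15.
   - t-BuMe2SiCl/imidazole gives the silyl ether F16.
   - Iodine–lithium exchange (t-BuLi, −78 °C), transmetallation with ZnCl2 and Negishi coupling with 4 (Pd(PPh3)4, THF, 50 °C) give, with retention at the cyclopropane, the coupled silyl ether F17.
   - Bu4NF returns 6.

Further compounds
F1 | step 6 | 2-[2-[(E)-2-(4-methoxybenzyloxy)ethenyl]-2-methylcyclopropyl]-3-methylcyclopent-2-en-1-one (cis, configured as 8) | COc1ccc(CO/C=C/[C@@]2(C)C[C@H]2C3=C(C)CCC3=O)cc1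
F2 | step 6 | 1α-(4-methoxybenzyl) ether of 10 | COc1ccc(CO[C@@H]2C=C(C)CC=C3C(=O)CC[C@]23C)cc1
F3 | step 17 | 1α-tert-butyldimethylsilyl ether of 12 | CC(C)(C)[Si](C)(C)O[C@@H]1[C@@H]2O[C@]2(C)CC[C@H]2C(=O)CC[C@]12C
F4 | step 17 | 7α-nitrile (1α-silyloxy, 2α,3α-epoxy, 6α-H) | CC(C)(C)[Si](C)(C)O[C@@H]1[C@@H]2O[C@]2(C)CC[C@H]2[C@H](C#N)CC[C@]12C
F5 | step 17 | 7α-carbaldehyde | CC(C)(C)[Si](C)(C)O[C@@H]1[C@@H]2O[C@]2(C)CC[C@H]2[C@H](C=O)CC[C@]12C
F6 | step 17 | 7α-ethynyl compound | CC(C)(C)[Si](C)(C)O[C@@H]1[C@@H]2O[C@]2(C)CC[C@H]2[C@H](C#C)CC[C@]12C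
F7 | step 17 | methyl 3-(core-7α-yl)prop-2-ynoate | CC(C)(C)[Si](C)(C)O[C@@H]1[C@@H]2O[C@]2(C)CC[C@H]2[C@H](C#CC(=O)OC)CC[C@]12C
F8 | step 17 | methyl (2Z)-3-(core-7α-yl)but-2-enoate | CC(C)(C)[Si](C)(C)O[C@@H]1[C@@H]2O[C@]2(C)CC[C@H]2[C@H](/C(C)=C\C(=O)OC)CC[C@]12C
F9 | step 17 | (2Z)-3-(core-7α-yl)but-2-en-1-ol | CC(C)(C)[Si](C)(C)O[C@@H]1[C@@H]2O[C@]2(C)CC[C@H]2[C@H](/C(C)=C\CO)CC[C@]12C
F10 | step 17 | (2Z)-3-(core-7α-yl)but-2-enal | CC(C)(C)[Si](C)(C)O[C@@H]1[C@@H]2O[C@]2(C)CC[C@H]2[C@H](/C(C)=C\C=O)CC[C@]12C
F11 | step 17 | (3E,5Z)-6-(core-7α-yl)hepta-3,5-dien-2-one | CC(C)(C)[Si](C)(C)O[C@@H]1[C@@H]2O[C@]2(C)CC[C@H]2[C@H](/C(C)=C\C=C\C(C)=O)CC[C@]12C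
F12 | step 17 | 1α-silyl ether of the deacetyl target | CC(C)(C)[Si](C)(C)O[C@@H]1[C@@H]2O[C@]2(C)CC[C@H]2[C@H](/C(C)=C\C=C\C(C)(C)O)CC[C@]12C
F13 | step 17 | deacetyl target (1α-OH diol) | O[C@@H]1[C@@H]2O[C@]2(C)CC[C@H]2[C@H](/C(C)=C\C=C\C(C)(C)O)CC[C@]12C
F14 | step 3 | (Z)-3-iodo-2-methylprop-2-en-1-ol | OC/C(C)=C\I
F15 | step 3 | cis-(2-iodo-1-methylcyclopropyl)methanol (configured as 6) | OC[C@@]1(C)C[C@H]1I
F16 | step 3 | tert-butyldimethylsilyl ether of F15 | CC(C)(C)[Si](C)(C)OC[C@@]1(C)C[C@H]1I
F17 | step 3 | tert-butyldimethylsilyl ether of 6 | CC(C)(C)[Si](C)(C)OC[C@@]1(C)C[C@H]1C2=C(C)CCC2=O
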